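**Strategy.** Ring A (the hydroxylated cyclohexane) is numbered C1 (CH–iPr), C2, C3 (CH2), C4 (C–OH), C5 (CH–CO2H), C6 (CH–alkenyl). Everything rests on closing it by the C1–C2 bond: iPr–C1–C2H2–C3H2–C4(O) is the retron of an ene reaction in which a 2-methylprop-1-enyl group on C6 adds through C1 to the CH2 end of a vinyl ketone (C2=C3–C4=O) and becomes isopropenyl. The precursor is an acyclic β-keto ester made by one catalytic asymmetric nitro-Michael addition; cyclisation sets C1 and equilibrates C5. The same cyclohexanone supplies both halves through a hydroxy lactone, dehydrated to the butenolide acid or opened and acylated.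

Key step: step 3

Assumption: the route is written for the enantiomer of the amine–thiourea that delivers the β-keto ester to the face of the nitroalkene which gives 6 with the (R) centre.

**Step 1**
Reactants: 1 3-methylbut-2-enal; 2 nitromethane
Product: 4 (1E)-4-methyl-1-nitropenta-1,3-diene, via nitroaldol 3 (not isolated)
Conditions: 2 (5 equiv), KOtBu (5 mol%), THF/tBuOH, 0 °C; then MsCl, Et3N, CH2Cl2, 0 °C
Reagents that add atoms: none
Why: Henry reaction at the aldehyde carbon followed by mesylation and E1cB elimination should give the conjugated (E)-nitrodiene; no stereocentre is formed.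

**Step 2**
Reactants: 4 (1E)-4-methyl-1-nitropenta-1,3-diene; 5 methyl 5-methoxy-3-oxopentanoate
Product: 6 methyl (2RS)-5-methoxy-2-[(2R)-4-methyl-1-nitropent-3-en-2-yl]-3-oxopentanoate
Conditions: 5 (1.5 equiv), 1-[3,5-bis(trifluoromethyl)phenyl]-3-[trans-2-(dimethylamino)cyclohexyl]thiourea (10 mol%; enantiomer chosen for the (R) centre of 6), PhMe, rt
Reagents that add atoms: none
Why: Catalytic asymmetric Michael addition of a β-keto ester to a nitroalkene (1,4-addition, since the δ-carbon is disubstituted); the thiourea binds the nitro group and the ammonium-bound enol attacks one face, which sets the future C6 as (R), while the epimerisable α-carbon (future C5) is left uncontrolled.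

**Step 3**
Reactants: 6 methyl (2RS)-5-methoxy-2-[(2R)-4-methyl-1-nitropent-3-en-2-yl]-3-oxopentanoate
Product: 8 methyl (1S,2R,3S)-2-(nitromethyl)-6-oxo-3-(prop-1-en-2-yl)cyclohexane-1-carboxylate, via vinyl ketone 7 (not isolated)
Conditions: TsOH·H2O (5 mol%), 4 Å MS, PhMe, 80 °C; then solvent switch, SnCl4 (1.2 equiv), CH2Cl2 (0.01 M), −78 to −20 °C
Reagents that add atoms: none
Why: Acid-catalysed loss of methanol from the β-methoxy ketone unmasks the vinyl ketone 7, and in its SnCl4 complex the CH carbon (C1) of the 2-methylprop-1-enyl group bonds to the terminal CH2 (C2) while a methyl hydrogen passes to C3, leaving an isopropenyl group on C1; the closest known reaction type is the Lewis-acid-promoted type 1 intramolecular ene reaction of a 1,7-diene with an enone enophile. The cyclohexanone closes 6-endo-trig at the enone (C2 and C3 both end in the ring) and exo at the ene double bond. C1 is controlled by the existing C6 centre: allylic 1,3-strain holds the C6–H in the plane of the trisubstituted alkene, and a chair transition state with CH2NO2 equatorial should give the trans C1/C6 relation. C5 then equilibrates through the β-keto ester enol to the all-equatorial isomer, so one stereocentre fixes three. The step needs ene transfer to win over intermolecular Michael addition of the β-keto ester and over chloride capture of the tertiary cation, which high dilution and low temperature favour. The competing intramolecular hetero-Diels–Alder adduct is excluded by the substrate, because it would hold a bridgehead enol ether in a bicyclo[2.2.2]octene.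

**Step 4**
Reactants: 8 methyl (1S,2R,3S)-2-(nitromethyl)-6-oxo-3-(prop-1-en-2-yl)cyclohexane-1-carboxylate
Product: 9 methyl (1S,2R,3R)-2-(nitromethyl)-6-oxo-3-(propan-2-yl)cyclohexane-1-carboxylate
Conditions: H2 (1 atm), RhCl(PPh3)3 (5 mol%), PhH/EtOH, rt
Reagents that add atoms: none
Why: Homogeneous catalytic hydrogenation should saturate only the unhindered 1,1-disubstituted alkene and leave nitro, ketone and ester alone; no new stereocentre is formed.

**Step 5**
Reactants: 9 methyl (1S,2R,3R)-2-(nitromethyl)-6-oxo-3-(propan-2-yl)cyclohexane-1-carboxylate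
Product: 11 methyl (1S,2R,3R)-2-formyl-6-oxo-3-(propan-2-yl)cyclohexane-1-carboxylate, via disodium nitronate enolate 10 (not isolated)
Conditions: NaOMe (2.1 equiv), MeOH, 0 °C; then aq. TiCl3, NH4OAc (pH 5), 0 °C to rt
Reagents that add atoms: water O
Why: Nef reaction in its reductive TiCl3 form: the nitronate is reduced to the imine and hydrolysed to the aldehyde under buffered conditions that the β-keto ester should tolerate, and C6 (now α to the aldehyde) stays in or returns to the equatorial trans arrangement.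

**Step 6**
Reactants: 12 tert-butyl (diethoxyphosphoryl)acetate; 13 formaldehyde (as paraformaldehyde)
Product: 15 tert-butyl 2-(diethoxyphosphoryl)prop-2-enoate, via hydroxymethyl phosphonate 14 (not isolated)
Conditions: (CH2O)n, piperidine (10 mol%), AcOH (20 mol%), PhMe, reflux, Dean–Stark
Reagents that add atoms: none
Why: Knoevenagel condensation of the phosphonoacetate with formaldehyde under amine–acid catalysis, mild enough for the tert-butyl ester; no stereocentre is formed.

**Step 7**
Reactants: 11 methyl (1S,2R,3R)-2-formyl-6-oxo-3-(propan-2-yl)cyclohexane-1-carboxylate; 15 tert-butyl 2-(diethoxyphosphoryl)prop-2-enoate; 16 (4-methoxyphenyl)methanol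
Product: 18 methyl (1S,2S,3R)-2-[(1E)-3-tert-butoxy-2-{[(4-methoxyphenyl)methoxy]methyl}-3-oxoprop-1-en-1-yl]-6-oxo-3-(propan-2-yl)cyclohexane-1-carboxylate, via sodium phosphonate carbanion 17 (not isolated)
Conditions: 16 (2.2 equiv), NaH (2.2 equiv), THF, 0 °C; 15 (2.2 equiv), 0 °C; then 11, −20 °C to rt
Reagents that add atoms: none
Why: Tandem oxa-Michael addition and Horner–Wadsworth–Emmons olefination: the alkoxide adds to the phosphonoacrylate and the resulting carbanion olefinates the aldehyde (one equivalent is spent on the β-keto ester proton); an α-substituted phosphonate with a bulky ester and an α-branched aldehyde should give the (E)-alkene with the ring trans to the ester.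

**Step 8**
Reactants: 18 methyl (1S,2S,3R)-2-[(1E)-3-tert-butoxy-2-{[(4-methoxyphenyl)methoxy]methyl}-3-oxoprop-1-en-1-yl]-6-oxo-3-(propan-2-yl)cyclohexane-1-carboxylate
Product: 19 methyl (1S,2S,3R)-2-[(1E)-3-tert-butoxy-2-{[(4-methoxyphenyl)methoxy]methyl}-3-oxoprop-1-en-1-yl]-6-methylidene-3-(propan-2-yl)cyclohexane-1-carboxylate
Conditions: Zn, CH2Br2, TiCl4 (reagent preformed in THF, 0 °C), CH2Cl2, 0 °C to rt
Reagents that add atoms: dibromomethane BrCBr
Why: Takai–Lombardo methylenation: the non-basic zinc–titanium methylene reagent should olefinate the ketone in the presence of three esters without epimerising C5.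

**Step 9**
Reactants: 19 methyl (1S,2S,3R)-2-[(1E)-3-tert-butoxy-2-{[(4-methoxyphenyl)methoxy]methyl}-3-oxoprop-1-en-1-yl]-6-methylidene-3-(propan-2-yl)cyclohexane-1-carboxylate
Product: 21 tert-butyl (2E)-3-[(3aS,6R,7S,7aS)-3a-hydroxy-1-oxo-6-(propan-2-yl)octahydro-2-benzofuran-7-yl]-2-{[(4-methoxyphenyl)methoxy]methyl}prop-2-enoate, via diol ester 20 (not isolated)
Conditions: OsO4 (2 mol%), NMO (1.2 equiv), acetone/H2O, 0 °C; then PPTS (cat.), CH2Cl2, rt
Reagents that add atoms: osmium tetroxide O=[Os](=O)(=O)=O; N-methylmorpholine N-oxide C[N+]1([O-])CCOCC1; water O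
Why: Upjohn dihydroxylation of the electron-rich 1,1-disubstituted alkene in preference to the acrylate; OsO4 should attack the exocyclic alkene from the equatorial face (clear of the axial hydrogens on C2 and C6), which sets C4 with the hydroxyl equatorial and the CH2OH axial and cis to the ester, so that lactonisation follows.

**Step 10**
Reactants: 21 tert-butyl (2E)-3-[(3aS,6R,7S,7aS)-3a-hydroxy-1-oxo-6-(propan-2-yl)octahydro-2-benzofuran-7-yl]-2-{[(4-methoxyphenyl)methoxy]methyl}prop-2-enoate
Product: 22 tert-butyl (2E)-2-{[(4-methoxyphenyl)methoxy]methyl}-3-[(6R,7S)-1-oxo-6-(propan-2-yl)-1,3,4,5,6,7-hexahydro-2-benzofuran-7-yl]prop-2-enoate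
Conditions: methyl N-(triethylammoniosulfonyl)carbamate (2 equiv), PhH, 50 °C
Reagents that add atoms: none
Why: Burgess dehydration (syn elimination) of the tertiary β-hydroxy lactone through the cis, acidic hydrogen α to the lactone carbonyl should give the tetrasubstituted butenolide; the C4 and C5 stereocentres of this half are erased, as the second ring requires.

**Step 11**
Reactants: 22 tert-butyl (2E)-2-{[(4-methoxyphenyl)methoxy]methyl}-3-[(6R,7S)-1-oxo-6-(propan-2-yl)-1,3,4,5,6,7-hexahydro-2-benzofuran-7-yl]prop-2-enoate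
Product: 23 (2E)-2-{[(4-methoxyphenyl)methoxy]methyl}-3-[(6R,7S)-1-oxo-6-(propan-2-yl)-1,3,4,5,6,7-hexahydro-2-benzofuran-7-yl]prop-2-enoic acid
Conditions: SiO2, PhMe, 110 °C
Reagents that add atoms: none
Why: Silica-promoted thermal cleavage of the tert-butyl ester (loss of isobutene) should free the acrylic acid while the benzyl-type ether and the butenolide survive; no stereocentre is touched.

**Step 12**
Reactants: 21 tert-butyl (2E)-3-[(3aS,6R,7S,7aS)-3a-hydroxy-1-oxo-6-(propan-2-yl)octahydro-2-benzofuran-7-yl]-2-{[(4-methoxyphenyl)methoxy]methyl}prop-2-enoate; 23 (2E)-2-{[(4-methoxyphenyl)methoxy]methyl}-3-[(6R,7S)-1-oxo-6-(propan-2-yl)-1,3,4,5,6,7-hexahydro-2-benzofuran-7-yl]prop-2-enoic acid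
Product: 26 (1S,2S,3R,6S)-2-[(1E)-3-tert-butoxy-2-{[(4-methoxyphenyl)methoxy]methyl}-3-oxoprop-1-en-1-yl]-6-hydroxy-6-{[((2E)-2-{[(4-methoxyphenyl)methoxy]methyl}-3-[(6R,7S)-1-oxo-6-(propan-2-yl)-1,3,4,5,6,7-hexahydro-2-benzofuran-7-yl]prop-2-enoyl)oxy]methyl}-3-(propan-2-yl)cyclohexane-1-carboxylic acid, via lithium carboxylate 24 (not isolated), via acyl imidazole 25 (not isolated)
Conditions: 21, LiOH·H2O (1.05 equiv), THF/H2O, 0 °C, then evaporation and PhMe azeotrope; 23, 1,1'-carbonyldiimidazole (1.1 equiv), THF, rt; both combined in DMF, DBU (0.2 equiv), 0 °C to rt; aq. HCl to pH 3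
Reagents that add atoms: lithium hydroxide [Li+].[OH-]
Why: Lactone saponification followed by alcoholysis of an N-acylimidazole: hydroxide opens the γ-lactone far faster than it touches the tert-butyl ester, the carboxylate salt cannot relactonise, and the acyl imidazole (which does not form a mixed anhydride with a carboxylate) should acylate only the primary hydroxyl, not the tertiary one; no stereocentre changes.

**Step 13**
Reactants: 26 the protected dimer acid of step 12
Product: 27 (1S,2S,3R,6S)-2-[(1E)-2-carboxy-3-hydroxyprop-1-en-1-yl]-6-hydroxy-6-{[((2E)-2-(hydroxymethyl)-3-[(6R,7S)-1-oxo-6-(propan-2-yl)-1,3,4,5,6,7-hexahydro-2-benzofuran-7-yl]prop-2-enoyl)oxy]methyl}-3-(propan-2-yl)cyclohexane-1-carboxylic acid (CNP0071646.2)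
Conditions: TFA/CH2Cl2 (1:4), anisole (10 equiv), 0 °C
Reagents that add atoms: none
Why: Acidolysis should remove the tert-butyl ester and both 4-methoxybenzyl ethers in one operation (anisole traps the benzyl cation), while the tertiary alcohol, flanked by electron-poor groups, should not ionise at this temperature.

**Compound list**

1 | 3-methylbut-2-enal | CC(C)=CC=O | starting material
2 | nitromethane | C[N+](=O)[O-] | starting material
3 | 4-methyl-1-nitropent-3-en-2-ol (racemic nitroaldol) | CC(C)=CC(O)C[N+](=O)[O-] | intermediate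
4 | (1E)-4-methyl-1-nitropenta-1,3-diene | CC(C)=C/C=C/[N+](=O)[O-] | intermediate
5 | methyl 5-methoxy-3-oxopentanoate | COCCC(=O)CC(=O)OC | starting material
6 | methyl (2RS)-5-methoxy-2-[(2R)-4-methyl-1-nitropent-3-en-2-yl]-3-oxopentanoate | COCCC(=O)C(C(=O)OC)[C@@H](C=C(C)C)C[N+](=O)[O-] | intermediate
7 | methyl (2RS)-2-[(2R)-4-methyl-1-nitropent-3-en-2-yl]-3-oxopent-4-enoate | C=CC(=O)C(C(=O)OC)[C@@H](C=C(C)C)C[N+](=O)[O-] | intermediate
8 | methyl (1S,2R,3S)-2-(nitromethyl)-6-oxo-3-(prop-1-en-2-yl)cyclohexane-1-carboxylate (keto form, all-trans) | CC(=C)[C@H]1CCC(=O)[C@@H](C(=O)OC)[C@@H]1C[N+](=O)[O-] | intermediate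
9 | methyl (1S,2R,3R)-2-(nitromethyl)-6-oxo-3-(propan-2-yl)cyclohexane-1-carboxylate | CC(C)[C@H]1CCC(=O)[C@@H](C(=O)OC)[C@@H]1C[N+](=O)[O-] | intermediate
10 | disodium salt of 9 (ester enolate and nitronate) | CC(C)[C@H]1CCC([O-])=C(C(=O)OC)[C@@H]1C=[N+]([O-])[O-].[Na+].[Na+] | intermediate
11 | methyl (1S,2R,3R)-2-formyl-6-oxo-3-(propan-2-yl)cyclohexane-1-carboxylate | CC(C)[C@H]1CCC(=O)[C@@H](C(=O)OC)[C@@H]1C=O | intermediate
12 | tert-butyl (diethoxyphosphoryl)acetate | CCOP(=O)(OCC)CC(=O)OC(C)(C)C | starting material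
13 | formaldehyde (as paraformaldehyde) | C=O | starting material
14 | tert-butyl 2-(diethoxyphosphoryl)-3-hydroxypropanoate | CCOP(=O)(OCC)C(CO)C(=O)OC(C)(C)C | intermediate
15 | tert-butyl 2-(diethoxyphosphoryl)prop-2-enoate | CCOP(=O)(OCC)C(=C)C(=O)OC(C)(C)C | intermediate
16 | (4-methoxyphenyl)methanol | COc1ccc(CO)cc1 | starting material
17 | sodium salt (α-carbanion) of tert-butyl 2-(diethoxyphosphoryl)-3-[(4-methoxyphenyl)methoxy]propanoate | CCOP(=O)(OCC)[C-](COCc1ccc(OC)cc1)C(=O)OC(C)(C)C.[Na+] | intermediate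
18 | methyl (1S,2S,3R)-2-[(1E)-3-tert-butoxy-2-{[(4-methoxyphenyl)methoxy]methyl}-3-oxoprop-1-en-1-yl]-6-oxo-3-(propan-2-yl)cyclohexane-1-carboxylate | CC(C)[C@H]1CCC(=O)[C@@H](C(=O)OC)[C@@H]1/C=C(\COCc1ccc(OC)cc1)C(=O)OC(C)(C)C | intermediate
19 | methyl (1S,2S,3R)-2-[(1E)-3-tert-butoxy-2-{[(4-methoxyphenyl)methoxy]methyl}-3-oxoprop-1-en-1-yl]-6-methylidene-3-(propan-2-yl)cyclohexane-1-carboxylate | CC(C)[C@H]1CCC(=C)[C@@H](C(=O)OC)[C@@H]1/C=C(\COCc1ccc(OC)cc1)C(=O)OC(C)(C)C | intermediate
20 | methyl (1S,2S,3R,6S)-2-[(1E)-3-tert-butoxy-2-{[(4-methoxyphenyl)methoxy]methyl}-3-oxoprop-1-en-1-yl]-6-hydroxy-6-(hydroxymethyl)-3-(propan-2-yl)cyclohexane-1-carboxylate | CC(C)[C@H]1CC[C@@](O)(CO)[C@@H](C(=O)OC)[C@@H]1/C=C(\COCc1ccc(OC)cc1)C(=O)OC(C)(C)C | intermediate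
21 | tert-butyl (2E)-3-[(3aS,6R,7S,7aS)-3a-hydroxy-1-oxo-6-(propan-2-yl)octahydro-2-benzofuran-7-yl]-2-{[(4-methoxyphenyl)methoxy]methyl}prop-2-enoate (cis-fused hydroxy lactone) | CC(C)[C@H]1CC[C@@]2(O)COC(=O)[C@H]2[C@@H]1/C=C(\COCc1ccc(OC)cc1)C(=O)OC(C)(C)C | intermediate
22 | tert-butyl (2E)-2-{[(4-methoxyphenyl)methoxy]methyl}-3-[(6R,7S)-1-oxo-6-(propan-2-yl)-1,3,4,5,6,7-hexahydro-2-benzofuran-7-yl]prop-2-enoate | CC(C)[C@H]1CCC2=C([C@@H]1/C=C(\COCc1ccc(OC)cc1)C(=O)OC(C)(C)C)C(=O)OC2 | intermediate
23 | (2E)-2-{[(4-methoxyphenyl)methoxy]methyl}-3-[(6R,7S)-1-oxo-6-(propan-2-yl)-1,3,4,5,6,7-hexahydro-2-benzofuran-7-yl]prop-2-enoic acid | CC(C)[C@H]1CCC2=C([C@@H]1/C=C(\COCc1ccc(OC)cc1)C(=O)O)C(=O)OC2 | intermediate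
24 | lithium (1S,2S,3R,6S)-2-[(1E)-3-tert-butoxy-2-{[(4-methoxyphenyl)methoxy]methyl}-3-oxoprop-1-en-1-yl]-6-hydroxy-6-(hydroxymethyl)-3-(propan-2-yl)cyclohexane-1-carboxylate | CC(C)[C@H]1CC[C@@](O)(CO)[C@@H](C(=O)[O-])[C@@H]1/C=C(\COCc1ccc(OC)cc1)C(=O)OC(C)(C)C.[Li+] | intermediate
25 | N-acylimidazole of acid 23 | CC(C)[C@H]1CCC2=C([C@@H]1/C=C(\COCc1ccc(OC)cc1)C(=O)n1ccnc1)C(=O)OC2 | intermediate
26 | protected dimer acid (name as on the Product line of step 12) | CC(C)[C@H]1CC[C@@](O)(COC(=O)/C(=C/[C@H]2C3=C(CC[C@@H]2C(C)C)COC3=O)COCc2ccc(OC)cc2)[C@@H](C(=O)O)[C@@H]1/C=C(\COCc1ccc(OC)cc1)C(=O)OC(C)(C)C | intermediate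
27 | CNP0071646.2 (name as on the Product line of step 13) | CC(C)[C@H]1CC[C@@](O)(COC(=O)/C(=C/[C@H]2C3=C(CC[C@@H]2C(C)C)COC3=O)CO)[C@@H](C(=O)O)[C@@H]1/C=C(\CO)C(=O)O | target

**Step count.** Total: 13 steps. Longest linear sequence: 12 steps (steps 1–5 and 7–13; step 6 is a one-step side branch).

**Steps most likely to fail**

Step 3. The vinyl β-keto ester may be lost to intermolecular Michael addition and oligomerisation, or the tertiary cation may be captured by chloride, before ene ring closure takes place. The fallback sets out from 6 and comes back at 9, so that step 4 is skipped. Compound 6 is heated with catalytic TsOH in toluene and the vinyl ketone 7 is isolated. Benzeneselenol adds to the enone (CH2Cl2, rt) to give methyl (2RS)-2-[(2R)-4-methyl-1-nitropent-3-en-2-yl]-3-oxo-5-(phenylselanyl)pentanoate F1. Slow addition of Bu3SnH and AIBN in refluxing benzene generates the primary radical at C2, which should close the same C1–C2 bond by 6-exo-trig attack on the trisubstituted alkene through a chair-like transition state. The tertiary radical then takes hydrogen and gives the isopropyl compound 9 directly.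

Step 8. The cyclic β-keto ester is largely enolised, and protonation of the methylene reagent by the enol may stop the olefination. The fallback sets out from 18 and comes back at 19. (Trimethylsilyl)methyllithium with anhydrous CeCl3 (THF, −78 °C) should add to the ketone as a weakly basic organocerium reagent and give methyl (1S,2S,3R)-2-[(1E)-3-tert-butoxy-2-{[(4-methoxyphenyl)methoxy]methyl}-3-oxoprop-1-en-1-yl]-6-hydroxy-3-(propan-2-yl)-6-[(trimethylsilyl)methyl]cyclohexane-1-carboxylate F2 (either epimer at the carbinol carbon serves). Catalytic TsOH in CH2Cl2 then brings about Peterson elimination to the methylidene compound 19 without touching C5.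

Step 12. Acylation of the hindered primary hydroxyl of the carboxylate salt may be slow, and the base may shift the double bonds of the butenolide acyl donor before the ester forms. The fallback sets out from 21 and comes back at 27. The lactone is opened with LiOH as before to 24, and the carboxylate is alkylated with bromodiphenylmethane in DMF to give diphenylmethyl (1S,2S,3R,6S)-2-[(1E)-3-tert-butoxy-2-{[(4-methoxyphenyl)methoxy]methyl}-3-oxoprop-1-en-1-yl]-6-hydroxy-6-(hydroxymethyl)-3-(propan-2-yl)cyclohexane-1-carboxylate F3, whose bulky ester resists relactonisation. Carbodiimide esterification of its primary hydroxyl with acid 23 (EDC, DMAP, CH2Cl2, 0 °C) gives the diphenylmethyl ester of 26 F4. The conditions of step 13 (TFA, anisole) then remove the diphenylmethyl ester together with the other acid-labile groups and give 27.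

**Further compounds**

F1 | step 3 | methyl (2RS)-2-[(2R)-4-methyl-1-nitropent-3-en-2-yl]-3-oxo-5-(phenylselanyl)pentanoate | O=C(CC[Se]c1ccccc1)C(C(=O)OC)[C@@H](C=C(C)C)C[N+](=O)[O-]
F2 | step 8 | methyl (1S,2S,3R)-2-[(1E)-3-tert-butoxy-2-{[(4-methoxyphenyl)methoxy]methyl}-3-oxoprop-1-en-1-yl]-6-hydroxy-3-(propan-2-yl)-6-[(trimethylsilyl)methyl]cyclohexane-1-carboxylate (both epimers at C6) | CC(C)[C@H]1CCC(O)(C[Si](C)(C)C)[C@@H](C(=O)OC)[C@@H]1/C=C(\COCc1ccc(OC)cc1)C(=O)OC(C)(C)C
F3 | step 12 | diphenylmethyl (1S,2S,3R,6S)-2-[(1E)-3-tert-butoxy-2-{[(4-methoxyphenyl)methoxy]methyl}-3-oxoprop-1-en-1-yl]-6-hydroxy-6-(hydroxymethyl)-3-(propan-2-yl)cyclohexane-1-carboxylate | CC(C)[C@H]1CC[C@@](O)(CO)[C@@H](C(=O)OC(c2ccccc2)c2ccccc2)[C@@H]1/C=C(\COCc1ccc(OC)cc1)C(=O)OC(C)(C)C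
F4 | step 12 | diphenylmethyl ester of the protected dimer acid 26 | CC(C)[C@H]1CC[C@@](O)(COC(=O)/C(=C/[C@H]2C3=C(CC[C@@H]2C(C)C)COC3=O)COCc2ccc(OC)cc2)[C@@H](C(=O)OC(c2ccccc2)c2ccccc2)[C@@H]1/C=C(\COCc1ccc(OC)cc1)C(=O)OC(C)(C)C
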